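## The problem

Lespedezaflavanone C (28) is a 2,3-trans-dihydroflavonol. Ring C, a dihydropyranone, is fused through C4a–C8a to the phloroglucinol-type ring A and carries ring B at C2; ring A bears oxygen at C5, C7 and C8a and a prenyl group at C8, and ring B a second prenyl group next to its 4'-hydroxyl. The only stereocentres are the neighbours C2 (R, a benzylic ether carbon) and C3 (R, a carbinol α to the C4 ketone). The trans arrangement is both the outcome of an anti ring closure and the more stable one, so C3 can control C2, and both centres can be drawn from one (E)-alkene with a single asymmetric event. Once ring C exists both centres are fragile: base epimerises C3 by enolisation, opens ring C at O1–C2 and leads on to the flavonol, so the end of the synthesis must avoid base. Each prenyl group sits beside a phenol and closes to a chroman under strong protic or Lewis acid, and its alkene is attacked by electrophilic oxidants and by catalytic hydrogenation; this excludes peracids, dioxiranes, osmium reagents and benzyl ethers. Ring A is the regiochemical problem: a symmetrical phloroglucinol nucleus is prenylated on oxygen and carbon and at more than one site, and a ring A ketone with two free ortho-hydroxyls closes ring C toward 6- and 8-prenyl isomers alike, so O5 must be told apart from O1 before ring C is closed. The feature that opens a way is that C8 carries carbon while both its neighbours C7 and C8a carry oxygen, with the third oxygen on C5, para to C8, and hydrogen on C6 and C4a: this is the 2-alkyl-5-alkoxyresorcinol pattern that arises when a prenyl-substituted ynol ether (C8 and C8a) is inserted into a four-carbon alkoxyvinylketene (C7, C6, C5, C4a).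

## Retrosynthesis

**28 from 27 (O5–ethyl bond).** The last cut removes only the ethyl group on O5. It is kept to the end because it makes ring C closure unambiguous: only the oxygen on the other side of the ring A carbonyl is free to close. O5 is also the one oxygen peri to the C4 carbonyl, so a chelating Lewis acid with a nucleophilic counter-ion can find it among three free hydroxyls. Removing it earlier would bring back the 6-/8-prenyl problem. The forward step must dealkylate without base and without acid strong enough to cyclise the prenyl groups.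

**27 from 25 through 26 (O1–C2 bond).** Ring C is opened at O1–C2 to the epoxy ketone 25. Its Cα already has the configuration of C3 and its Cβ the configuration opposite to C2, so closure with inversion gives the trans product. The neighbouring options are weaker: oxa-Michael closure to a flavanone followed by C3 hydroxylation needs stereocontrol at two stages and an electrophilic oxidant or strong base, and a diol/Mitsunobu closure needs an electrophilic dihydroxylation that the prenyl alkenes would not survive. The precursor is acyclic. The forward step asks that the acid which frees the phenols (through 26) also steers the phenol on the future O1 to the benzylic carbon in a 6-endo opening, which the para oxygen of ring B favours.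

**25 from 24 (the two epoxide C–O bonds).** This leads to the (E)-chalcone 24, which has no stereocentre. The enone is the only alkene of 24 that a nucleophilic peroxide attacks, so the two prenyl alkenes are spared, which no electrophilic oxidant could do. The forward reaction must be a catalytic asymmetric nucleophilic epoxidation on an enone whose aroyl group is doubly ortho-substituted.

**24 from 19 and 22 (Cα=Cβ bond); 22 from 21; 21 from 20 and 5.** Retro-aldol condensation divides the molecule into the ring A acetophenone 19 (with C4 and C3) and the ring B aldehyde 22 (with C2). Both carry all phenols as MOM ethers, so base-mediated condensation is clean; acylating ring A with a cinnamoyl unit would need Friedel–Crafts acid. 22 comes from phenol 21 by protection, and 21 from 20 and 5 by ortho-C-prenylation, the para position of 20 being blocked by the formyl group.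

**19 from 17 through 18 (C4–C4a bond); 17 from 16; 16 from 15.** Removing the acetyl group leaves arene 17. It has a mirror plane through C8 and C5, so its two ring hydrogens are equivalent, each between a MOM ether and the ethoxy group. Metalation (18) can therefore occur in one way only; the carbon metalated becomes C4a and the MOM oxygen beside it O1. Electrophilic acylation would need acid, and ortho-formylation of a singly freed phenol followed by homologation to the methyl ketone costs three more steps. The price is that the distinction between O7 (free) and O1 (silylated), which the benzannulation creates, is surrendered in 15 → 16 → 17. What is kept is what ring C closure needs: O5 distinct from the other two, and the prenyl group locked between them.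

**15 from 4 and 10 (C7–C8 and C8a–C4a bonds; ring A).** Taking out the two-carbon unit C8–C8a with its prenyl and siloxy substituents leaves the four-carbon unit C7–C6–C5–C4a, the ethoxyvinylketene 11, which is stored as cyclobutenone 4; the two-carbon unit is siloxyalkyne 10. The competing cut, C8–prenyl (prenylation of a 5-alkoxyresorcinol), must control carbon against oxygen, C8 against C6 and mono- against bis-alkylation. Here the prenyl position is fixed by the connectivity of 10 and the ethoxy position by that of 4, so regiochemistry reduces to the orientation of a polarised ynol ether toward a ketene. A tetrasubstituted arene is exchanged for two small pieces without stereochemistry. The forward reaction needs a regioselective [2+2] event, a cyclobutenone that opens at a temperature the siloxyalkyne tolerates, and an alkyne that outcompetes the prenyl alkene for the ketene.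

**10 from 7 through 8 and 9; 7 from 5 and 6; 4 from 1 and 2 through 3.** The siloxyalkyne is cut at O–Si and C–O to the terminal enyne 7 (acetylide oxidation, then O-silylation), and 7 at its sp–sp3 bond to 5 and 6. Cyclobutenone 4 is the [2+2] adduct of ketene 3, made from 1, with ynol ether 2. Bromide 5 supplies both prenyl groups of the target.

## Roads not taken

**Alternative 1:** The cut is the O1–C8a bond. An anti aldol, (2R,3R)-1-[2,6-difluoro-4-(methoxymethoxy)phenyl]-3-hydroxy-2-(methoxymethoxy)-3-[4-(methoxymethoxy)-3-prenylphenyl]propan-1-one A2, would be made first. Its alkoxide at the future C2 would displace one of the two equivalent ortho fluorides, closing ring C with retention at C2 to give the 5-fluoroflavanone A1.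
- Merits: ring C closes under mild base without ambiguity because the difluoroaryl ketone is symmetrical; both stereocentres come from one aldol reaction and are untouched by the closure; the sequence to the flavanonol core is shorter than in the chosen plan.
- Weak points: A1 has fluorine where O5 must be and hydrogen where the C8 prenyl group must be. The fluorine must be exchanged for oxygen by a second substitution on a base-sensitive 3-alkoxyflavanone (acidic C3–H, O1–C2 bond ready to open). The prenyl group must then be put on C8 of a 5,7-dioxygenated flavanone, the least selective operation in this class (C6 against C8, carbon against oxygen). Placing the prenyl group before the closure would make the two fluorides unequal and remove the symmetry that is the asset of the route. An anti-selective, enantioselective glycolate aldol reaction of a hindered aryl ketone is a further demand.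
- Comparison: alternative 1 is better in ring C stereocontrol and shorter to the core. The chosen plan sets against this that the prenyl position and the status of O5 are settled before ring C is made, so the sensitive flavanonol needs only one dealkylation.

**Alternative 2:** The cuts are C8–C8a and C4a–C5; ring A is grown on a preformed ring C. The dihydropyranone (2R,3R)-5-bromo-2-[4-(tert-butyldimethylsilyloxy)-3-prenylphenyl]-4-oxo-3,4-dihydro-2H-pyran-3-yl benzoate A4 would react at its C4a=C8a double bond with the diene 1-methoxy-7-methyl-1,3-bis(trimethylsilyloxy)octa-1,3,6-triene A5. The adduct would aromatise by three eliminations (bromide, the methoxy group and one silyloxy group) to 3-O-benzoyl-4'-O-(tert-butyldimethylsilyl)-lespedezaflavanone C A3.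
- Merits: highly convergent; ring A arrives with its prenyl group in place and O5 and O7 free, so no ring A dealkylation is needed; the stereocentres are made on a small ring.
- Weak points: A4 is a vinylogous ester and a reluctant 2π partner. A5 carries a substituent on its reacting terminus, which slows the cycloaddition and raises a geometry problem in its preparation. The aromatising eliminations need acid or base in the presence of a C3 ester α to the ketone and a C2 benzylic ether, the two groups through which ring C is lost (β-elimination, retro-oxa-Michael opening). The benzoate must then be removed from a base-sensitive flavanonol.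
- Comparison: if the annulation worked, this road would be shorter after the stereocentres are set and would avoid the final dealkylation, a real advantage. The chosen plan sets against it a ring A annulation of an established type, run before any stereocentre exists, and a ring C sequence whose steps are all known on prenylated chalcones.

**Alternative 3:** The cuts are C3–C4 and O1–C2. The salicylaldehyde 2-hydroxy-4,6-bis(methoxymethoxy)-3-prenylbenzaldehyde A7 would be turned under a chiral phosphoric acid into an α-methoxy ortho-quinone methide. This would add to the enol ester (E)-2-[4-(tert-butyldimethylsilyloxy)-3-prenylphenyl]ethenyl benzoate A8 to give the 3-benzoyloxy-4-methoxyflavan A6.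
- Merits: ring C and both of its stereocentres form in one catalytic, convergent step, and the protecting groups suit the prenyl groups.
- Weak points: enol esters are weak partners for ortho-quinone methides, and the catalyst would have to control three contiguous centres with a doubly ortho-substituted aldehyde component. C4 arrives at the wrong oxidation level: the C4 ether must be hydrolysed and the benzylic alcohol oxidised to the ketone next to an electron-rich ring and two prenyl groups. The benzoate must be removed at the end. A7 itself contains the whole ring A problem (prenyl between two oxygens, one of them free), which this plan does not address.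
- Comparison: alternative 3 makes ring C in fewer steps and with catalytic stereocontrol, which the chosen sequence of condensation, epoxidation and ring closure cannot match. The chosen plan sets against it that every ring C step is of a known type on close relatives, that C4 is at the ketone level throughout, and that it supplies the ring A substitution that alternative 3 takes for granted.

Key step: step 4

Remarks on the chemistry (assumptions):
- Prenyl = 3-methylbut-2-en-1-yl, MOM = methoxymethyl, TIPS = triisopropylsilyl; flavonoid numbering is used for ring positions.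
- Poly-L-leucine is taken to epoxidise 24 with the facial sense it shows for the parent chalcone, giving the (2R,3S)-epoxide; were the sense opposite, poly-D-leucine would be used.
- Ethynylmagnesium bromide (THF solution) and poly-L-leucine are taken as purchased.

## Route

Step 1
Reactants: 1 acetyl chloride; 2 ethoxyacetylene
Product: 4 3-ethoxycyclobut-2-en-1-one, via ketene 3 (not isolated)
Conditions: Et3N, Et2O, 0 °C to rt (2 in excess)
Reagents that add atoms: none
Why: Et3N dehydrochlorinates 1 to ketene 3, which the ynol ether 2 traps in a regioselective [2+2] cycloaddition (its terminal, nucleophilic carbon bonds to the ketene carbonyl carbon), the standard entry to 3-alkoxycyclobutenones.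

Step 2
Reactants: 5 prenyl bromide (1-bromo-3-methylbut-2-ene); 6 ethynylmagnesium bromide
Product: 7 5-methylhex-4-en-1-yne
Conditions: CuCl (5 mol %), THF, 0 °C to rt
Reagents that add atoms: none
Why: CuCl-catalysed coupling of an alkynyl Grignard reagent with an allylic bromide; substitution at the primary carbon of the prenyl system should give the skipped enyne, which is distilled.

Step 3
Reactants: 7 5-methylhex-4-en-1-yne
Product: 10 triisopropyl[(5-methylhex-4-en-1-yn-1-yl)oxy]silane, via lithium acetylide 8 (not isolated), via lithium ynolate 9 (not isolated)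
Conditions: n-BuLi, THF, −78 °C; LiOO-t-Bu (from t-BuOOH, LiN(SiMe3)2), −78 to 0 °C; TIPSOTf, −78 to 0 °C
Reagents that add atoms: tert-butyl hydroperoxide, CC(C)(C)OO; triisopropylsilyl trifluoromethanesulfonate, CC(C)[Si](C(C)C)(C(C)C)OS(=O)(=O)C(F)(F)F
Why: Oxidation of a lithium acetylide by lithium tert-butyl peroxide gives the lithium ynolate, and the bulky silyl triflate silylates it on oxygen; the terminal alkyne C–H is far more acidic than the doubly allylic CH2, so one equivalent of base is selective.

Step 4
Reactants: 4 3-ethoxycyclobut-2-en-1-one; 10 triisopropyl[(5-methylhex-4-en-1-yn-1-yl)oxy]silane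
Product: 15 5-ethoxy-2-(3-methylbut-2-en-1-yl)-3-[(triisopropylsilyl)oxy]phenol, via vinylketene 11 (not isolated), via vinylcyclobutenone 12 (not isolated), via dienylketene 13 (not isolated), via cyclohexadienone 14 (not isolated)
Conditions: PhMe, 80 °C then 110 °C, sealed tube (4 in slight excess)
Reagents that add atoms: none
Why: Danheiser benzannulation, the closest known reaction type being the union of a cyclobutenone with a trialkylsiloxyalkyne to give a resorcinol monosilyl ether. Heat opens 4 by 4π-electrocyclic ring opening to vinylketene 11. The ynol ether 10 adds across the ketene C=C bond in a [2+2] cycloaddition, its prenyl-bearing carbon (the nucleophilic one, β to oxygen) bonding to the ketene carbonyl carbon (C7–C8) and its siloxy carbon to the ketene α-carbon (C8a–C4a), to give 12. A second 4π opening gives dienylketene 13, and ring A closes by thermal disrotatory 6π-electrocyclisation (re-forming the C6–C7 bond that the first opening broke) to dienone 14, which tautomerises to phenol 15. No stereocentre is formed; the one in 12 is lost on ring opening. The step needs regiocontrol in the [2+2] event, secured by the polarisation of the siloxyalkyne, and chemoselectivity for the alkyne over the trisubstituted prenyl alkene, secured by the far greater nucleophilicity of the ynol ether. The connectivity of the two partners fixes the prenyl group between two oxygens and the ethoxy group para to it, which is the ring A pattern of 28.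

Step 5
Reactants: 15 5-ethoxy-2-(3-methylbut-2-en-1-yl)-3-[(triisopropylsilyl)oxy]phenol
Product: 16 5-ethoxy-2-(3-methylbut-2-en-1-yl)benzene-1,3-diol
Conditions: TBAF, THF, 0 °C; aq. NH4Cl
Reagents that add atoms: none
Why: Fluoride cleaves the aryl silyl ether under neutral to basic conditions that leave the acid-sensitive ortho-prenylresorcinol intact.

Step 6
Reactants: 16 5-ethoxy-2-(3-methylbut-2-en-1-yl)benzene-1,3-diol
Product: 17 5-ethoxy-1,3-bis(methoxymethoxy)-2-(3-methylbut-2-en-1-yl)benzene
Conditions: MOMCl, i-Pr2NEt, CH2Cl2, 0 °C to rt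
Reagents that add atoms: chloromethyl methyl ether, COCCl
Why: Standard MOM protection of both phenols; the acetals direct the metalation of step 7, survive the basic steps 10 and 11, and leave under the acid of step 12, to which the ethyl ether is inert.

Step 7
Reactants: 17 5-ethoxy-1,3-bis(methoxymethoxy)-2-(3-methylbut-2-en-1-yl)benzene
Product: 19 1-[6-ethoxy-2,4-bis(methoxymethoxy)-3-(3-methylbut-2-en-1-yl)phenyl]ethan-1-one, via aryllithium 18 (not isolated)
Conditions: n-BuLi, TMEDA, THF, 0 °C; MeC(O)N(OMe)Me, −78 °C to rt; aq. NH4Cl
Reagents that add atoms: N-methoxy-N-methylacetamide, CC(=O)N(C)OC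
Why: Directed ortho-metalation: 17 is mirror-symmetric, its two ring C–H positions are equivalent and each lies between a MOM ether and the ethoxy group, so one aryllithium forms; the Weinreb amide stops at the ketone through its chelated tetrahedral adduct.

Step 8
Reactants: 20 4-hydroxybenzaldehyde; 5 prenyl bromide (1-bromo-3-methylbut-2-ene)
Product: 21 4-hydroxy-3-(3-methylbut-2-en-1-yl)benzaldehyde
Conditions: KOH, H2O, rt
Reagents that add atoms: none
Why: ortho-C-Alkylation of a phenoxide in water, where hydrogen bonding to oxygen favours attack through carbon; the para position is blocked, and the O-prenyl ether and bis-prenylated by-products are separated.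

Step 9
Reactants: 21 4-hydroxy-3-(3-methylbut-2-en-1-yl)benzaldehyde
Product: 22 4-(methoxymethoxy)-3-(3-methylbut-2-en-1-yl)benzaldehyde
Conditions: MOMCl, i-Pr2NEt, CH2Cl2, 0 °C to rt
Reagents that add atoms: chloromethyl methyl ether, COCCl
Why: Standard MOM protection; masking the phenol keeps the aldehyde electrophilic in step 10 and the enone electrophilic in step 11.

Step 10
Reactants: 19 1-[6-ethoxy-2,4-bis(methoxymethoxy)-3-(3-methylbut-2-en-1-yl)phenyl]ethan-1-one; 22 4-(methoxymethoxy)-3-(3-methylbut-2-en-1-yl)benzaldehyde
Product: 24 (E)-1-[6-ethoxy-2,4-bis(methoxymethoxy)-3-(3-methylbut-2-en-1-yl)phenyl]-3-[4-(methoxymethoxy)-3-(3-methylbut-2-en-1-yl)phenyl]prop-2-en-1-one, via aldol adduct 23 (not isolated)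
Conditions: KOH, EtOH/H2O, rt
Reagents that add atoms: none
Why: Claisen–Schmidt condensation: aldol addition followed by E1cB dehydration gives the (E)-enone; neither partner has a free phenol or another enolisable position, and MOM-protected prenylated acetophenones of this substitution type are known to condense under these conditions.

Step 11
Reactants: 24 (E)-1-[6-ethoxy-2,4-bis(methoxymethoxy)-3-(3-methylbut-2-en-1-yl)phenyl]-3-[4-(methoxymethoxy)-3-(3-methylbut-2-en-1-yl)phenyl]prop-2-en-1-one
Product: 25 [(2R,3S)-3-[4-(methoxymethoxy)-3-(3-methylbut-2-en-1-yl)phenyl]oxiran-2-yl][6-ethoxy-2,4-bis(methoxymethoxy)-3-(3-methylbut-2-en-1-yl)phenyl]methanone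
Conditions: poly-L-leucine, urea·H2O2, DBU, THF, rt
Reagents that add atoms: hydrogen peroxide (as its urea adduct), OO
Why: Juliá–Colonna epoxidation, a Weitz–Scheffer conjugate addition of hydroperoxide anion held on the helical polypeptide, whose N-terminal NH groups bind the enone and expose one face; the (E)-geometry is transferred to a trans epoxide, so Cα (future C3, R) and Cβ (future C2, S before inversion) are set together, and the electron-rich prenyl alkenes are inert to the nucleophilic oxidant.

Step 12
Reactants: 25 [(2R,3S)-3-[4-(methoxymethoxy)-3-(3-methylbut-2-en-1-yl)phenyl]oxiran-2-yl][6-ethoxy-2,4-bis(methoxymethoxy)-3-(3-methylbut-2-en-1-yl)phenyl]methanone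
Product: 27 (2R,3R)-5-ethoxy-3,7-dihydroxy-2-[4-hydroxy-3-(3-methylbut-2-en-1-yl)phenyl]-8-(3-methylbut-2-en-1-yl)-2,3-dihydro-4H-chromen-4-one, via epoxy triol 26 (not isolated)
Conditions: HCl (aq.), MeOH/THF, 40–50 °C
Reagents that add atoms: none
Why: Acid cleaves the three MOM acetals, and the phenol freed next to the ketone opens the protonated epoxide at the benzylic carbon (6-endo, favoured by the para oxygen of ring B) with inversion, giving C2 (R), while C3 keeps the Cα configuration (R); the trans product is also the thermodynamic one, and because O5 is ethylated only the oxygen beside the prenyl group can close, so only the 8-prenyl isomer can form.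

Step 13
Reactants: 27 (2R,3R)-5-ethoxy-3,7-dihydroxy-2-[4-hydroxy-3-(3-methylbut-2-en-1-yl)phenyl]-8-(3-methylbut-2-en-1-yl)-2,3-dihydro-4H-chromen-4-one
Product: 28 lespedezaflavanone C, (2R,3R)-3,5,7-trihydroxy-2-[4-hydroxy-3-(3-methylbut-2-en-1-yl)phenyl]-8-(3-methylbut-2-en-1-yl)-2,3-dihydro-4H-chromen-4-one
Conditions: MgI2·OEt2, THF, 65 °C; dil. aq. HCl
Reagents that add atoms: none
Why: Chelation-assisted dealkylation: magnesium bridges the C4 carbonyl and the peri O5, and iodide removes the ethyl group by SN2 attack; this reaction type is known for 5-alkoxy-8-prenylflavanones with free phenols and touches neither stereocentre nor the prenyl groups.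

## Compound list

1 | acetyl chloride | CC(=O)Cl | starting material
2 | ethoxyacetylene | C#COCC | starting material
3 | ketene | C=C=O | intermediate
4 | 3-ethoxycyclobut-2-en-1-one | CCOC1=CC(=O)C1 | intermediate
5 | prenyl bromide (1-bromo-3-methylbut-2-ene) | CC(C)=CCBr | starting material
6 | ethynylmagnesium bromide | C#C[Mg]Br | starting material
7 | 5-methylhex-4-en-1-yne | CC(C)=CCC#C | intermediate
8 | (5-methylhex-4-en-1-yn-1-yl)lithium | [Li]C#CCC=C(C)C | intermediate
9 | lithium 5-methylhex-4-en-1-yn-1-olate | [Li+].[O-]C#CCC=C(C)C | intermediate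
10 | triisopropyl[(5-methylhex-4-en-1-yn-1-yl)oxy]silane | CC(C)=CCC#CO[Si](C(C)C)(C(C)C)C(C)C | intermediate
11 | 3-ethoxybuta-1,3-dien-1-one | C=C(OCC)C=C=O | intermediate
12 | 4-(1-ethoxyethenyl)-2-(3-methylbut-2-en-1-yl)-3-[(triisopropylsilyl)oxy]cyclobut-2-en-1-one (racemic) | C=C(OCC)C1C(=O)C(CC=C(C)C)=C1O[Si](C(C)C)(C(C)C)C(C)C | intermediate
13 | 5-ethoxy-2-(3-methylbut-2-en-1-yl)-3-[(triisopropylsilyl)oxy]hexa-1,3,5-trien-1-one, ketene carbon and ethoxyvinyl group cis on the C3=C4 bond | C=C(OCC)/C=C(\C(CC=C(C)C)=C=O)O[Si](C(C)C)(C(C)C)C(C)C | intermediate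
14 | 5-ethoxy-2-(3-methylbut-2-en-1-yl)-3-[(triisopropylsilyl)oxy]cyclohexa-2,4-dien-1-one | O=C1CC(OCC)=CC(O[Si](C(C)C)(C(C)C)C(C)C)=C1CC=C(C)C | intermediate
15 | 5-ethoxy-2-(3-methylbut-2-en-1-yl)-3-[(triisopropylsilyl)oxy]phenol | CC(C)=CCc1c(O)cc(OCC)cc1O[Si](C(C)C)(C(C)C)C(C)C | intermediate
16 | 5-ethoxy-2-(3-methylbut-2-en-1-yl)benzene-1,3-diol | CCOc1cc(O)c(CC=C(C)C)c(O)c1 | intermediate
17 | 5-ethoxy-1,3-bis(methoxymethoxy)-2-(3-methylbut-2-en-1-yl)benzene | CCOc1cc(OCOC)c(CC=C(C)C)c(OCOC)c1 | intermediate
18 | [6-ethoxy-2,4-bis(methoxymethoxy)-3-(3-methylbut-2-en-1-yl)phenyl]lithium | [Li]c1c(OCC)cc(OCOC)c(CC=C(C)C)c1OCOC | intermediate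
19 | 1-[6-ethoxy-2,4-bis(methoxymethoxy)-3-(3-methylbut-2-en-1-yl)phenyl]ethan-1-one | CC(=O)c1c(OCC)cc(OCOC)c(CC=C(C)C)c1OCOC | intermediate
20 | 4-hydroxybenzaldehyde | O=Cc1ccc(O)cc1 | starting material
21 | 4-hydroxy-3-(3-methylbut-2-en-1-yl)benzaldehyde | CC(C)=CCc1cc(C=O)ccc1O | intermediate
22 | 4-(methoxymethoxy)-3-(3-methylbut-2-en-1-yl)benzaldehyde | CC(C)=CCc1cc(C=O)ccc1OCOC | intermediate
23 | 1-[6-ethoxy-2,4-bis(methoxymethoxy)-3-(3-methylbut-2-en-1-yl)phenyl]-3-hydroxy-3-[4-(methoxymethoxy)-3-(3-methylbut-2-en-1-yl)phenyl]propan-1-one (racemic) | CCOc1cc(OCOC)c(CC=C(C)C)c(OCOC)c1C(=O)CC(O)c2ccc(OCOC)c(CC=C(C)C)c2 | intermediate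
24 | (E)-1-[6-ethoxy-2,4-bis(methoxymethoxy)-3-(3-methylbut-2-en-1-yl)phenyl]-3-[4-(methoxymethoxy)-3-(3-methylbut-2-en-1-yl)phenyl]prop-2-en-1-one | CCOc1cc(OCOC)c(CC=C(C)C)c(OCOC)c1C(=O)/C=C/c2ccc(OCOC)c(CC=C(C)C)c2 | intermediate
25 | [(2R,3S)-3-[4-(methoxymethoxy)-3-(3-methylbut-2-en-1-yl)phenyl]oxiran-2-yl][6-ethoxy-2,4-bis(methoxymethoxy)-3-(3-methylbut-2-en-1-yl)phenyl]methanone | CCOc1cc(OCOC)c(CC=C(C)C)c(OCOC)c1C(=O)[C@@H]2O[C@H]2c3ccc(OCOC)c(CC=C(C)C)c3 | intermediate
26 | [(2R,3S)-3-[4-hydroxy-3-(3-methylbut-2-en-1-yl)phenyl]oxiran-2-yl][6-ethoxy-2,4-dihydroxy-3-(3-methylbut-2-en-1-yl)phenyl]methanone | CCOc1cc(O)c(CC=C(C)C)c(O)c1C(=O)[C@@H]2O[C@H]2c3ccc(O)c(CC=C(C)C)c3 | intermediate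
27 | (2R,3R)-5-ethoxy-3,7-dihydroxy-2-[4-hydroxy-3-(3-methylbut-2-en-1-yl)phenyl]-8-(3-methylbut-2-en-1-yl)-2,3-dihydro-4H-chromen-4-one | CC(C)=CCc1cc([C@H]2Oc3c(CC=C(C)C)c(O)cc(OCC)c3C(=O)[C@@H]2O)ccc1O | intermediate
28 | lespedezaflavanone C, (2R,3R)-3,5,7-trihydroxy-2-[4-hydroxy-3-(3-methylbut-2-en-1-yl)phenyl]-8-(3-methylbut-2-en-1-yl)-2,3-dihydro-4H-chromen-4-one | CC(C)=CCc1cc([C@H]2Oc3c(CC=C(C)C)c(O)cc(O)c3C(=O)[C@@H]2O)ccc1O | target

## Step count and least certain steps

Total step count: 13. Longest linear sequence: 10 steps (steps 2, 3, 4, 5, 6, 7, 10, 11, 12 and 13, from 5 to 28).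

**Step 4 (key step).** The ethoxy group stabilises 4 as a vinylogous ester, so the first ring opening may need temperatures at which the siloxyalkyne isomerises to a silylketene. The phenol product may also capture vinylketene as an aryl ester faster than the alkyne does, and the cascade may stall at the vinylcyclobutenone stage.
Fallback (sets out from 10, with commercial ethyl vinyl ether as the second component; returns at 15): the same vinylketene is made at room temperature by a photochemical Wolff rearrangement, so the phenol appears only in a later thermal stage when no ketene is left. Ethyl vinyl ether is lithiated (t-BuLi, THF) to 1-ethoxyvinyllithium F1, which N-methoxy-N-methylacetamide acetylates to 3-ethoxybut-3-en-2-one F2. Trifluoroacetylation of its lithium enolate (LiN(SiMe3)2, CF3CO2CH2CF3) gives 5-ethoxy-1,1,1-trifluorohex-5-ene-2,4-dione F3, and detrifluoroacetylative diazo transfer (MsN3, Et3N) gives 1-diazo-3-ethoxybut-3-en-2-one F4. Irradiation of F4 with 10 gives 11 and then 12 by the same [2+2] event, and brief heating completes the passage through 13 and 14 to 15.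

**Step 13.** Iodide attack on the ethyl carbon is slower than on a methyl group. Prolonged heating with the Lewis acid may bring acid-induced closure of a prenyl group onto its neighbouring phenol, or epimerisation through ring opening, before dealkylation is complete.
Fallback (sets out from 4, returns at 28): the spectator alkoxy group of the benzannulation is changed to methoxy, for which this dealkylation is the directly known case. Dilute aqueous HCl hydrolyses 4 to cyclobutane-1,3-dione F5, and Me3SiCHN2 in MeOH/Et2O methylates its enol to 3-methoxycyclobut-2-en-1-one F6. F6 and 10 are taken through the operations of steps 4 to 12 unchanged. The benzannulation passes through 3-methoxybuta-1,3-dien-1-one F7, the methoxy vinylcyclobutenone F8, the methoxy dienylketene F9 and the methoxy cyclohexadienone F10 to 5-methoxy-2-prenyl-3-(triisopropylsilyloxy)phenol F11. Desilylation gives 5-methoxy-2-prenylbenzene-1,3-diol F12, protection gives 5-methoxy-1,3-bis(methoxymethoxy)-2-prenylbenzene F13, and lithiation to the methoxy aryllithium F14 followed by acetylation gives the methoxy acetophenone F15. Condensation with 22 gives, through the methoxy aldol adduct F16, the methoxy chalcone F17; epoxidation gives the methoxy epoxy ketone F18; acid gives, through the methoxy epoxy triol F19, 5-O-methyl-lespedezaflavanone C F20, which MgI2·OEt2 demethylates to 28.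

**Step 12.** After protonation of the epoxide several processes compete with the wanted 6-endo closure: solvolysis of the benzylic C–O bond by methanol without ring closure; 1,2-aryl migration; attack of the phenol at Cα to give a five-membered ring; and acid-induced chroman formation at the ring A prenyl group once both neighbouring phenols are free.
Fallback (sets out from 25, returns at 27): ring C is closed before the phenols beside the prenyl groups are unmasked. Benzyl mercaptan with SnCl4 at −20 °C opens the epoxide at the benzylic carbon and removes only the chelated MOM ether on the future O1. This gives (2S)-3-(benzylsulfanyl)-1-[6-ethoxy-2-hydroxy-4-(methoxymethoxy)-3-prenylphenyl]-2-hydroxy-3-[4-(methoxymethoxy)-3-prenylphenyl]propan-1-one F21, as either epimer at the sulfur-bearing carbon. The descriptor at C2 changes only because sulfur raises the priority of the neighbouring carbon. AgBF4 in CH2Cl2 at 0 °C ionises the C–S bond and the free phenol closes ring C, trans by the same preference, to the 7,4'-bis(methoxymethyl) ether of 27 F22. Dilute methanolic HCl at room temperature then removes the two remaining acetals from the closed ring.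

**Step 11.** Facial discrimination may be poor and conversion slow, because the ring A carbonyl is twisted out of conjugation by its two ortho substituents and the substrate is bulky for the polypeptide.
Fallback (sets out from 22 and from 17 through 18, returns at 25): the stereocentres are set on a small ring B cinnamamide and ring A is attached afterwards. Horner–Wadsworth–Emmons reaction of 22 with diethyl (2-morpholino-2-oxoethyl)phosphonate (NaH, THF) gives (E)-3-[4-(methoxymethoxy)-3-prenylphenyl]-1-(morpholin-4-yl)prop-2-en-1-one F23. Lanthanide–BINOL-catalysed nucleophilic epoxidation (Sm(O-i-Pr)3, the BINOL antipode that gives the (2R,3S) product, Ph3As=O, t-BuOOH) gives the epoxy amide [(2R,3S)-3-[4-(methoxymethoxy)-3-prenylphenyl]oxiran-2-yl](morpholin-4-yl)methanone F24. Aryllithium 18, made from 17 as in step 7, adds to the morpholine amide at −78 °C to give 25.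

**Step 7.** Deprotonation of the benzylic-allylic CH2 of the prenyl group, which is flanked by two coordinating MOM ethers, may compete with ring metalation. Proton transfer from the acetyl donor to the hindered aryllithium would return 17.
Fallback (sets out from 17, returns at 19): the carbanion is made by halogen–metal exchange and the ketone by oxidation. NBS (1 equiv, MeCN, −20 °C) brominates the very electron-rich ring at one of its two equivalent positions to give 2-bromo-1-ethoxy-3,5-bis(methoxymethoxy)-4-prenylbenzene F25. n-BuLi at −78 °C exchanges bromine for lithium (giving 18 without an acidic partner present), and acetaldehyde gives the carbinol 1-[6-ethoxy-2,4-bis(methoxymethoxy)-3-prenylphenyl]ethanol F26. Dess–Martin periodinane buffered with NaHCO3 oxidises F26 to 19.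

## Further compounds

F1 | step 4 | 1-ethoxyvinyllithium | [Li]C(=C)OCC
F2 | step 4 | 3-ethoxybut-3-en-2-one | C=C(OCC)C(C)=O
F3 | step 4 | 5-ethoxy-1,1,1-trifluorohex-5-ene-2,4-dione | C=C(OCC)C(=O)CC(=O)C(F)(F)F
F4 | step 4 | 1-diazo-3-ethoxybut-3-en-2-one | C=C(OCC)C(=O)C=[N+]=[N-]
F5 | step 13 | cyclobutane-1,3-dione | O=C1CC(=O)C1
F6 | step 13 | 3-methoxycyclobut-2-en-1-one | COC1=CC(=O)C1
F7 | step 13 | 3-methoxybuta-1,3-dien-1-one | C=C(OC)C=C=O
F8 | step 13 | 4-(1-methoxyethenyl)-2-(3-methylbut-2-en-1-yl)-3-[(triisopropylsilyl)oxy]cyclobut-2-en-1-one (racemic) | C=C(OC)C1C(=O)C(CC=C(C)C)=C1O[Si](C(C)C)(C(C)C)C(C)C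
F9 | step 13 | 5-methoxy-2-(3-methylbut-2-en-1-yl)-3-[(triisopropylsilyl)oxy]hexa-1,3,5-trien-1-one, ketene carbon and methoxyvinyl group cis | C=C(OC)/C=C(\C(CC=C(C)C)=C=O)O[Si](C(C)C)(C(C)C)C(C)C
F10 | step 13 | 5-methoxy-2-(3-methylbut-2-en-1-yl)-3-[(triisopropylsilyl)oxy]cyclohexa-2,4-dien-1-one | O=C1CC(OC)=CC(O[Si](C(C)C)(C(C)C)C(C)C)=C1CC=C(C)C
F11 | step 13 | 5-methoxy-2-(3-methylbut-2-en-1-yl)-3-[(triisopropylsilyl)oxy]phenol | CC(C)=CCc1c(O)cc(OC)cc1O[Si](C(C)C)(C(C)C)C(C)C
F12 | step 13 | 5-methoxy-2-(3-methylbut-2-en-1-yl)benzene-1,3-diol | COc1cc(O)c(CC=C(C)C)c(O)c1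
F13 | step 13 | 5-methoxy-1,3-bis(methoxymethoxy)-2-(3-methylbut-2-en-1-yl)benzene | COc1cc(OCOC)c(CC=C(C)C)c(OCOC)c1
F14 | step 13 | [6-methoxy-2,4-bis(methoxymethoxy)-3-(3-methylbut-2-en-1-yl)phenyl]lithium | [Li]c1c(OC)cc(OCOC)c(CC=C(C)C)c1OCOC
F15 | step 13 | 1-[6-methoxy-2,4-bis(methoxymethoxy)-3-(3-methylbut-2-en-1-yl)phenyl]ethan-1-one | CC(=O)c1c(OC)cc(OCOC)c(CC=C(C)C)c1OCOC
F16 | step 13 | 3-hydroxy-1-[6-methoxy-2,4-bis(methoxymethoxy)-3-(3-methylbut-2-en-1-yl)phenyl]-3-[4-(methoxymethoxy)-3-(3-methylbut-2-en-1-yl)phenyl]propan-1-one (racemic) | COc1cc(OCOC)c(CC=C(C)C)c(OCOC)c1C(=O)CC(O)c2ccc(OCOC)c(CC=C(C)C)c2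
F17 | step 13 | (E)-1-[6-methoxy-2,4-bis(methoxymethoxy)-3-(3-methylbut-2-en-1-yl)phenyl]-3-[4-(methoxymethoxy)-3-(3-methylbut-2-en-1-yl)phenyl]prop-2-en-1-one | COc1cc(OCOC)c(CC=C(C)C)c(OCOC)c1C(=O)/C=C/c2ccc(OCOC)c(CC=C(C)C)c2
F18 | step 13 | [(2R,3S)-3-[4-(methoxymethoxy)-3-(3-methylbut-2-en-1-yl)phenyl]oxiran-2-yl][6-methoxy-2,4-bis(methoxymethoxy)-3-(3-methylbut-2-en-1-yl)phenyl]methanone | COc1cc(OCOC)c(CC=C(C)C)c(OCOC)c1C(=O)[C@@H]2O[C@H]2c3ccc(OCOC)c(CC=C(C)C)c3
F19 | step 13 | [(2R,3S)-3-[4-hydroxy-3-(3-methylbut-2-en-1-yl)phenyl]oxiran-2-yl][2,4-dihydroxy-6-methoxy-3-(3-methylbut-2-en-1-yl)phenyl]methanone | COc1cc(O)c(CC=C(C)C)c(O)c1C(=O)[C@@H]2O[C@H]2c3ccc(O)c(CC=C(C)C)c3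
F20 | step 13 | (2R,3R)-3,7-dihydroxy-2-[4-hydroxy-3-(3-methylbut-2-en-1-yl)phenyl]-5-methoxy-8-(3-methylbut-2-en-1-yl)-2,3-dihydro-4H-chromen-4-one | CC(C)=CCc1cc([C@H]2Oc3c(CC=C(C)C)c(O)cc(OC)c3C(=O)[C@@H]2O)ccc1O
F21 | step 12 | (2S)-3-(benzylsulfanyl)-1-[6-ethoxy-2-hydroxy-4-(methoxymethoxy)-3-(3-methylbut-2-en-1-yl)phenyl]-2-hydroxy-3-[4-(methoxymethoxy)-3-(3-methylbut-2-en-1-yl)phenyl]propan-1-one (C3 epimers) | CCOc1cc(OCOC)c(CC=C(C)C)c(O)c1C(=O)[C@H](O)C(SCc2ccccc2)c3ccc(OCOC)c(CC=C(C)C)c3
F22 | step 12 | (2R,3R)-5-ethoxy-3-hydroxy-7-(methoxymethoxy)-2-[4-(methoxymethoxy)-3-(3-methylbut-2-en-1-yl)phenyl]-8-(3-methylbut-2-en-1-yl)-2,3-dihydro-4H-chromen-4-one | CC(C)=CCc1cc([C@H]2Oc3c(CC=C(C)C)c(OCOC)cc(OCC)c3C(=O)[C@@H]2O)ccc1OCOC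
F23 | step 11 | (E)-3-[4-(methoxymethoxy)-3-(3-methylbut-2-en-1-yl)phenyl]-1-(morpholin-4-yl)prop-2-en-1-one | CC(C)=CCc1cc(/C=C/C(=O)N2CCOCC2)ccc1OCOC
F24 | step 11 | [(2R,3S)-3-[4-(methoxymethoxy)-3-(3-methylbut-2-en-1-yl)phenyl]oxiran-2-yl](morpholin-4-yl)methanone | O=C(N1CCOCC1)[C@@H]2O[C@H]2c3ccc(OCOC)c(CC=C(C)C)c3
F25 | step 7 | 2-bromo-1-ethoxy-3,5-bis(methoxymethoxy)-4-(3-methylbut-2-en-1-yl)benzene | CCOc1cc(OCOC)c(CC=C(C)C)c(OCOC)c1Br
F26 | step 7 | 1-[6-ethoxy-2,4-bis(methoxymethoxy)-3-(3-methylbut-2-en-1-yl)phenyl]ethan-1-ol (racemic) | CC(O)c1c(OCC)cc(OCOC)c(CC=C(C)C)c1OCOC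
A1 | alternative 1 | (2R,3R)-5-fluoro-3,7-bis(methoxymethoxy)-2-[4-(methoxymethoxy)-3-(3-methylbut-2-en-1-yl)phenyl]-2,3-dihydro-4H-chromen-4-one | CC(C)=CCc1cc([C@H]2Oc3cc(OCOC)cc(F)c3C(=O)[C@@H]2OCOC)ccc1OCOC
A2 | alternative 1 | (2R,3R)-1-[2,6-difluoro-4-(methoxymethoxy)phenyl]-3-hydroxy-2-(methoxymethoxy)-3-[4-(methoxymethoxy)-3-(3-methylbut-2-en-1-yl)phenyl]propan-1-one | CC(C)=CCc1cc([C@@H](O)[C@@H](OCOC)C(=O)c2c(F)cc(OCOC)cc2F)ccc1OCOC
A3 | alternative 2 | 3-O-benzoyl-4'-O-(tert-butyldimethylsilyl)-lespedezaflavanone C | CC(C)=CCc1cc([C@H]2Oc3c(CC=C(C)C)c(O)cc(O)c3C(=O)[C@@H]2OC(=O)c4ccccc4)ccc1O[Si](C)(C)C(C)(C)C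
A4 | alternative 2 | (2R,3R)-5-bromo-2-[4-(tert-butyldimethylsilyloxy)-3-(3-methylbut-2-en-1-yl)phenyl]-4-oxo-3,4-dihydro-2H-pyran-3-yl benzoate | CC(C)=CCc1cc([C@H]2OC=C(Br)C(=O)[C@@H]2OC(=O)c3ccccc3)ccc1O[Si](C)(C)C(C)(C)C
A5 | alternative 2 | 1-methoxy-7-methyl-1,3-bis(trimethylsilyloxy)octa-1,3,6-triene | COC(O[Si](C)(C)C)=CC(O[Si](C)(C)C)=CCC=C(C)C
A6 | alternative 3 | 2,3-trans-3,4-trans-3-benzoyloxy-4-methoxy-5,7-bis(methoxymethoxy)-8-(3-methylbut-2-en-1-yl)-2-[4-(tert-butyldimethylsilyloxy)-3-(3-methylbut-2-en-1-yl)phenyl]flavan | CC(C)=CCc1cc([C@H]2Oc3c(CC=C(C)C)c(OCOC)cc(OCOC)c3[C@@H](OC)[C@@H]2OC(=O)c4ccccc4)ccc1O[Si](C)(C)C(C)(C)C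
A7 | alternative 3 | 2-hydroxy-4,6-bis(methoxymethoxy)-3-(3-methylbut-2-en-1-yl)benzaldehyde | O=Cc1c(OCOC)cc(OCOC)c(CC=C(C)C)c1O
A8 | alternative 3 | (E)-2-[4-(tert-butyldimethylsilyloxy)-3-(3-methylbut-2-en-1-yl)phenyl]ethenyl benzoate | CC(C)=CCc1cc(/C=C/OC(=O)c2ccccc2)ccc1O[Si](C)(C)C(C)(C)C
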